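**Retrosynthetic overview**
- The route rests on the C6–C6'' bond between the two rings A: it is flanked by the oxygen-bearing carbons C5, C7, C5'' and C7'', and the oxygens on C8a/C8a'' (para to it, the future O1/O1'') must be told apart from those on C5 and C7.
- Target ⇐ hexabenzyl ether (hydrogenolysis) ⇐ 6,6'-bichromone plus two aryl groups (rings B) by rhodium-catalysed asymmetric 1,4-addition, which sets C2 and C2''.
- Bichromone ⇐ 3,3'-diacetylbiphenyl-4,4'-diol (C2 from an amide acetal, O1 from the only free phenol); the four ethyl ethers are exchanged for benzyl at the achiral chromone stage, so that no Lewis acid meets the finished stereocentres.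
- Biphenyldiol ⇐ 2,2'-bi(3-ethoxycyclobutenone) + 2 ethoxyacetylene: a double benzannulation builds both rings A around the C6–C6'' bond already in place; the bicyclobutenone comes from 3-ethoxycyclobutenone through its 2-iodide.
- Ring order: both rings A together, then both rings C, then rings B attached as intact aryl groups.

Key step: step 3

Assumption: the target SMILES fixes only C2 and C2'' (both S) and leaves the hindered C6–C6'' axis open, so compounds from the diacetyl stage onwards are carried as atropisomer mixtures and the product is the (2S,2''S) compound without regard to the axis.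

**Step 1**
Reactants: 1 3-ethoxycyclobut-2-en-1-one
Product: 2 3-ethoxy-2-iodocyclobut-2-en-1-one
Conditions: NIS, MeCN, 0 °C to rt, dark
Reagents that add atoms: N-iodosuccinimide, O=C1CCC(=O)N1I
Why: Electrophilic α-iodination of a vinylogous ester: C2 is the nucleophilic enol-ether carbon, attack on NIS gives an oxocarbenium ion that loses the C2 proton, and C4 does not compete because its enol would be a cyclobutadiene.

**Step 2**
Reactants: 2 3-ethoxy-2-iodocyclobut-2-en-1-one (two molecules)
Product: 4 2,2'-bi(3-ethoxycyclobut-2-en-1-one), via stannane 3 (not isolated)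
Conditions: Me3SnSnMe3 (0.55 equiv), Pd(PPh3)4 (cat.), CuI (cat.), DMF, 50 °C
Reagents that add atoms: none
Why: Stille–Kelly reductive homocoupling: zerovalent palladium inserts into the weak C2–I bond, the distannane turns part of 2 into stannane 3, and copper-assisted Stille coupling of 3 with the remaining 2 forms the C2–C2' bond below the temperature at which the four-membered ring opens; palladium/copper Stille couplings that join two four-membered enone rings through their alkoxy-enone carbons are known for cyclobutenediones, and zerovalent nickel is avoided because it inserts into the acyl–C4 bond of cyclobutenones.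

**Step 3**
Reactants: 4 2,2'-bi(3-ethoxycyclobut-2-en-1-one), 5 ethoxyacetylene
Product: 7 2,2',6,6'-tetraethoxybiphenyl-4,4'-diol, via monoarene 6 (not isolated)
Conditions: 5 (8 equiv, hexanes solution), toluene, sealed tube, 85 °C; then KOH, MeOH, rt
Reagents that add atoms: ethoxyacetylene (5), C#COCC
Why: Proposed new method: each cyclobutenone opens thermally (four-electron electrocyclic cleavage of C1–C4) to a vinylketene, the polarised ynol ether adds to it in a [2+2] sense with its unsubstituted carbon on the ketene carbonyl carbon (the future C8a–C4a bond) and its ethoxy-bearing carbon on the ketene α-carbon (the future C5–C6 bond), and the resulting 4-vinylcyclobutenone opens to a dienylketene. Each ring A is then closed by six-electron electrocyclisation of that dienylketene, which re-forms the C8–C8a bond, and the cyclohexadienone tautomerises to the phenol. The closest known reaction is the Danheiser benzannulation of a single cyclobutenone with an alkoxyacetylene; new here is its twofold use on a 2,2'-linked bis(3-alkoxycyclobutenone), where the ketene α-carbon carries the second four-membered ring. No stereocentre is formed. The selectivity needed is regiochemical, both ethoxy groups ortho and the hydroxyl para to the C6–C6'' bond, and it is fixed by the ketene–ynol ether polarity; the excess of 5 traps each vinylketene before the second ring opens, which suppresses collapse of a 1,2-bisketene to a cyclobutenedione, and the methanolic KOH returns any phenol that a vinylketene has acylated.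

**Step 4**
Reactants: 7 2,2',6,6'-tetraethoxybiphenyl-4,4'-diol
Product: 8 1,1'-(2,2',6,6'-tetraethoxy-4,4'-dihydroxybiphenyl-3,3'-diyl)di(ethan-1-one)
Conditions: AcOH, BF3·OEt2, 80 °C; aq. NaOAc
Reagents that add atoms: acetic acid, CC(=O)O
Why: Friedel–Crafts C-acetylation of a 3,5-dialkoxyphenol (O-acetylation and boron-assisted Fries shift): on each ring only the two equivalent positions ortho to the free hydroxyl are open, and the first acetyl group, held as its BF2 chelate, deactivates that ring so that one acetyl enters per ring.

**Step 5**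
Reactants: 8 1,1'-(2,2',6,6'-tetraethoxy-4,4'-dihydroxybiphenyl-3,3'-diyl)di(ethan-1-one)
Product: 10 5,5',7,7'-tetraethoxy-4H,4'H-[6,6'-bichromene]-4,4'-dione, via bis-enaminone 9 (not isolated)
Conditions: Me2NCH(OMe)2, toluene, 100 °C; concentrate; then AcOH, 80 °C
Reagents that add atoms: N,N-dimethylformamide dimethyl acetal, COC(OC)N(C)C
Why: Condensation of each methyl ketone with the amide acetal gives the enaminone, and acid-promoted 6-endo conjugate addition of the neighbouring phenol followed by loss of dimethylamine closes ring C as a chromone (enaminone route to chromones); the only free hydroxyl is the one para to the biaryl bond, so it alone can become O1 and the biaryl carbon becomes C6.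

**Step 6**
Reactants: 10 5,5',7,7'-tetraethoxy-4H,4'H-[6,6'-bichromene]-4,4'-dione
Product: 11 5,5',7,7'-tetrahydroxy-4H,4'H-[6,6'-bichromene]-4,4'-dione
Conditions: BBr3 (excess), CH2Cl2, −78 °C to rt; MeOH, H2O
Reagents that add atoms: none
Why: BBr3 cleavage of aryl ethyl ethers through aryloxyboranes and bromoethane, placed here because the bichromone has no stereocentre to lose and its ring C, which now holds O1 in place, is not opened by the anhydrous Lewis acid; the C5 ethers go first through chelation to the C4 carbonyl.

**Step 7**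
Reactants: 11 5,5',7,7'-tetrahydroxy-4H,4'H-[6,6'-bichromene]-4,4'-dione
Product: 12 5,5',7,7'-tetrakis(benzyloxy)-4H,4'H-[6,6'-bichromene]-4,4'-dione
Conditions: BnBr, K2CO3, Bu4NI (cat.), dry DMF, 70 °C
Reagents that add atoms: benzyl bromide, BrCc1ccccc1
Why: Williamson O-benzylation; the C7 hydroxyls react readily and the chelated, hindered C5 hydroxyls need the polar solvent, iodide catalysis and heat, while dry carbonate avoids hydroxide opening of ring C.

**Step 8**
Reactants: 12 5,5',7,7'-tetrakis(benzyloxy)-4H,4'H-[6,6'-bichromene]-4,4'-dione, 13 4-(benzyloxy)phenylboronic acid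
Product: 14 (2S,2'S)-5,5',7,7'-tetrakis(benzyloxy)-2,2'-bis[4-(benzyloxy)phenyl]-[6,6'-bichromane]-4,4'-dione
Conditions: [Rh(OH)(cod)]2 (cat.), (S)-MeO-F12-BIPHEP, 13 (5 equiv), toluene/H2O, rt to 40 °C
Reagents that add atoms: 4-(benzyloxy)phenylboronic acid (13), OB(O)c1ccc(OCc2ccccc2)cc1
Why: Rhodium-catalysed asymmetric 1,4-addition of an arylboronic acid to a chromone (Hayashi–Miyaura reaction): the aryl–rhodium species formed by transmetalation adds to C2 of each chromone and water protonates the rhodium enolate, the electron-poor bisphosphine (S)-6,6'-dimethoxy-2,2'-bis[bis(3,4,5-trifluorophenyl)phosphino]biphenyl giving a catalyst active enough for this weak acceptor; the (S)-configured ligand should deliver the aryl group to the Re face of C2 (the same sense by which (S)-biaryl bisphosphines give (S)-3-arylcyclohexanones), which sets 2S and 2''S independently under catalyst control, and the minor (2R,2''S) isomer is removed by chromatography.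

**Step 9**
Reactants: 14 (2S,2'S)-5,5',7,7'-tetrakis(benzyloxy)-2,2'-bis[4-(benzyloxy)phenyl]-[6,6'-bichromane]-4,4'-dione
Product: 15 succedaneaflavanone
Conditions: H2 (1 atm), Pd/C, EtOAc/MeOH, rt
Reagents that add atoms: none
Why: Hydrogenolysis of the six benzyl ethers over Pd/C under neutral conditions, which leaves the acid- and base-labile C2 stereocentres untouched; the O-benzyl groups cleave faster than the ring C2–O1 bond, so the reaction is stopped at six equivalents of hydrogen.

**Compound list**
1 | 3-ethoxycyclobut-2-en-1-one | CCOC1=CC(=O)C1 | starting material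
2 | 3-ethoxy-2-iodocyclobut-2-en-1-one | CCOC1=C(I)C(=O)C1 | intermediate
3 | 3-ethoxy-2-(trimethylstannyl)cyclobut-2-en-1-one | CCOC1=C([Sn](C)(C)C)C(=O)C1 | intermediate (not isolated)
4 | 2,2'-bi(3-ethoxycyclobut-2-en-1-one) | O=C1CC(OCC)=C1C1=C(OCC)CC1=O | intermediate
5 | ethoxyacetylene | C#COCC | starting material
6 | 2-(2,6-diethoxy-4-hydroxyphenyl)-3-ethoxycyclobut-2-en-1-one | O=C1CC(OCC)=C1c1c(OCC)cc(O)cc1OCC | intermediate (not isolated)
7 | 2,2',6,6'-tetraethoxybiphenyl-4,4'-diol | CCOc1cc(O)cc(OCC)c1-c1c(OCC)cc(O)cc1OCC | intermediate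
8 | 1,1'-(2,2',6,6'-tetraethoxy-4,4'-dihydroxybiphenyl-3,3'-diyl)di(ethan-1-one) | CCOc1cc(O)c(C(C)=O)c(OCC)c1-c1c(OCC)cc(O)c(C(C)=O)c1OCC | intermediate
9 | (2E,2'E)-1,1'-(2,2',6,6'-tetraethoxy-4,4'-dihydroxybiphenyl-3,3'-diyl)bis[3-(dimethylamino)prop-2-en-1-one] | CCOc1cc(O)c(C(=O)/C=C/N(C)C)c(OCC)c1-c1c(OCC)cc(O)c(C(=O)/C=C/N(C)C)c1OCC | intermediate (not isolated)
10 | 5,5',7,7'-tetraethoxy-4H,4'H-[6,6'-bichromene]-4,4'-dione | CCOc1cc2occc(=O)c2c(OCC)c1-c1c(OCC)cc2occc(=O)c2c1OCC | intermediate
11 | 5,5',7,7'-tetrahydroxy-4H,4'H-[6,6'-bichromene]-4,4'-dione | Oc1cc2occc(=O)c2c(O)c1-c1c(O)cc2occc(=O)c2c1O | intermediate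
12 | 5,5',7,7'-tetrakis(benzyloxy)-4H,4'H-[6,6'-bichromene]-4,4'-dione | O=c1ccoc2cc(OCc3ccccc3)c(-c3c(OCc4ccccc4)cc4occc(=O)c4c3OCc3ccccc3)c(OCc3ccccc3)c12 | intermediate
13 | 4-(benzyloxy)phenylboronic acid | OB(O)c1ccc(OCc2ccccc2)cc1 | starting material
14 | (2S,2'S)-5,5',7,7'-tetrakis(benzyloxy)-2,2'-bis[4-(benzyloxy)phenyl]-[6,6'-bichromane]-4,4'-dione | O=C1C[C@@H](c2ccc(OCc3ccccc3)cc2)Oc2cc(OCc3ccccc3)c(-c3c(OCc4ccccc4)cc4c(c3OCc3ccccc3)C(=O)C[C@@H](c3ccc(OCc5ccccc5)cc3)O4)c(OCc3ccccc3)c21 | intermediate
15 | succedaneaflavanone, (2S,2''S)-6,6''-binaringenin | O=C1C[C@@H](c2ccc(O)cc2)Oc2cc(O)c(-c3c(O)cc4c(c3O)C(=O)C[C@@H](c3ccc(O)cc3)O4)c(O)c21 | target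

**Step count**
Total steps: 9. Longest linear sequence: 9 steps (1 to 15).

**Steps most likely to fail**

Step 3 (double benzannulation). Both four-membered rings may open before either vinylketene is trapped, and the 1,2-bisketene would then close irreversibly to a cyclobutenedione. The vinylketenes may also oligomerise, or ethoxyacetylene may lose ethylene on heating and feed ketene into side reactions. The fallback makes the biaryl bond by known oxidative aryl–aryl coupling. It sets out from no numbered compound but from commercial phloroglucinol F1, and it rejoins the route at 7. Phloroglucinol F1 is etherified with EtOH/HCl to 3,5-diethoxyphenol F2, which is silylated (i-Pr3SiCl, imidazole, DMF) to (3,5-diethoxyphenoxy)triisopropylsilane F3. Lithiation with n-BuLi/TMEDA in THF at 0 °C takes place between the two ethoxy groups, because the bulky silyl ether shields its own ortho positions, and gives [2,6-diethoxy-4-(triisopropylsilyloxy)phenyl]lithium F4. Oxidative dimerisation with anhydrous CuCl2 (THF, −78 °C to rt) gives 2,2',6,6'-tetraethoxy-4,4'-bis(triisopropylsilyloxy)biphenyl F5, and Bu4NF in THF frees 7. The para hydroxyl is then distinguished from the ortho ethers by the order of protection.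

Step 2 (homocoupling of the iodocyclobutenone). Zerovalent palladium may insert into the strained acyl–C4 bond, the iodide may be reduced without coupling, or the ring may open thermally during the reaction. The fallback does not couple two rings but builds both four-membered rings onto a C–C bond made first. It sets out from 5 and rejoins the route at 4. Ethoxyacetylene 5 is dimerised under Hay conditions (CuCl, TMEDA, O2, acetone, 0 °C) to 1,4-diethoxybuta-1,3-diyne F6, which is used at once in solution. Treatment with ketene gas in CH2Cl2 at 0 °C brings about two successive ketene–ynol ether [2+2] cycloadditions, each placing the ketene carbonyl carbon on the alkyne carbon remote from oxygen. The first gives 3-ethoxy-2-(ethoxyethynyl)cyclobut-2-en-1-one F7 and the second gives 4.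

Step 8 (double asymmetric 1,4-addition). Aryl transfer to the electron-rich, crowded bichromone may be slower than protodeboronation, facial selectivity may be poor at one of the two sites, or β-aryloxide elimination from the rhodium enolate may open ring C. The fallback sets C2 by delivery of hydrogen to a flavone, not by delivery of the aryl group. It sets out from 12 and rejoins the route at 14. Oxidative Heck-type C2-arylation of 12 with 13 (Pd(OCOCF3)2 cat., Cu(OAc)2, DMF, 80 °C) gives 5,5',7,7'-tetrakis(benzyloxy)-2,2'-bis[4-(benzyloxy)phenyl]-4H,4'H-[6,6'-bichromene]-4,4'-dione F8; the same compound is reached by dehydrogenating stereochemically impure 14 with I2 in DMSO. Asymmetric hydrogenation with a ruthenium N-heterocyclic carbene catalyst ([Ru(cod)(2-methylallyl)2], the chiral imidazolinium salt SINpEt·HBF4, KOt-Bu, H2 under pressure, toluene/hexane) reduces C2=C3 and C4=O to the cis-configured (2S,2'S,4S,4'S)-5,5',7,7'-tetrakis(benzyloxy)-2,2'-bis[4-(benzyloxy)phenyl]-[6,6'-bichromane]-4,4'-diol F9. The carbene enantiomer is chosen to give the 2S series. Dess–Martin periodinane in CH2Cl2 oxidises the carbinols back to ketones and returns 14.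

**Further compounds**
F1 | step 3 | phloroglucinol | Oc1cc(O)cc(O)c1
F2 | step 3 | 3,5-diethoxyphenol | CCOc1cc(O)cc(OCC)c1
F3 | step 3 | (3,5-diethoxyphenoxy)triisopropylsilane | CCOc1cc(O[Si](C(C)C)(C(C)C)C(C)C)cc(OCC)c1
F4 | step 3 | [2,6-diethoxy-4-(triisopropylsilyloxy)phenyl]lithium | [Li]c1c(OCC)cc(O[Si](C(C)C)(C(C)C)C(C)C)cc1OCC
F5 | step 3 | 2,2',6,6'-tetraethoxy-4,4'-bis(triisopropylsilyloxy)biphenyl | CCOc1cc(O[Si](C(C)C)(C(C)C)C(C)C)cc(OCC)c1-c1c(OCC)cc(O[Si](C(C)C)(C(C)C)C(C)C)cc1OCC
F6 | step 2 | 1,4-diethoxybuta-1,3-diyne | CCOC#CC#COCC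
F7 | step 2 | 3-ethoxy-2-(ethoxyethynyl)cyclobut-2-en-1-one | CCOC#CC1=C(OCC)CC1=O
F8 | step 8 | 5,5',7,7'-tetrakis(benzyloxy)-2,2'-bis[4-(benzyloxy)phenyl]-4H,4'H-[6,6'-bichromene]-4,4'-dione | O=c1cc(-c2ccc(OCc3ccccc3)cc2)oc2cc(OCc3ccccc3)c(-c3c(OCc4ccccc4)cc4oc(-c5ccc(OCc6ccccc6)cc5)cc(=O)c4c3OCc3ccccc3)c(OCc3ccccc3)c12
F9 | step 8 | (2S,2'S,4S,4'S)-5,5',7,7'-tetrakis(benzyloxy)-2,2'-bis[4-(benzyloxy)phenyl]-[6,6'-bichromane]-4,4'-diol | O[C@H]1C[C@@H](c2ccc(OCc3ccccc3)cc2)Oc2cc(OCc3ccccc3)c(-c3c(OCc4ccccc4)cc4c(c3OCc3ccccc3)[C@@H](O)C[C@@H](c3ccc(OCc5ccccc5)cc3)O4)c(OCc3ccccc3)c21
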